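Numbering each ring so that C1 carries the acetyl group, C3 the methyl group and C5 the bridge, both rings are cut at C2–C3 and C5–C6. Read from methyl to methyl (CH3–C3–C4–C5–CH2–C5′–C4′–C3′–CH3), the two rings then share a nine-carbon chain oxygenated at C4 and C4′, the skeleton of nonane-3,7-dione, and each C2–C1–C6 remainder is a malonyl unit. The key step condenses this chain, as its bis(triisopropylsilyl enol ether) with both enol ethers on the outer α-carbons, with two molecules of malonyl dichloride: four C–C bonds and both benzene rings form in one operation, leaving C1–H for a final double acetylation.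

Key step: step 4

Remarks
- The target has no stereocentre and is achiral, so there is no enantiomer to select. The structures are consistent by atom count (C9H16O2 chain + 2 C3H2Cl2O2 − 4 HCl = C15H16O6) and needed no correction.
- The chain is carried as a bis(enol silane), never as free nonane-3,7-dione. A free 1,5-diketone enolate would be expected to close by intramolecular aldol reaction, and a basic metal enolate would deprotonate malonyl dichloride to a ketene.
- "Chain C1–C9" means the nonane chain of 6 and 8; "ring C1–C6" is the ring numbering of the first paragraph.

Route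

Step 1
Reactants: 1 glutaryl dichloride; 2 N,O-dimethylhydroxylamine hydrochloride
Product: 3 N1,N5-dimethoxy-N1,N5-dimethylpentanediamide
Conditions: 2 (2.2 equiv), pyridine (4.6 equiv), CH2Cl2, 0 °C → rt
Reagents that add atoms: N,O-dimethylhydroxylamine hydrochloride, CNOC.Cl
Why: Twofold N-acylation of the secondary hydroxylamine by the diacid chloride (Weinreb amide formation) is fast, stops at the amide and needs no differentiation of the two identical ends.

Step 2
Reactants: 3 N1,N5-dimethoxy-N1,N5-dimethylpentanediamide; 4 vinylmagnesium bromide
Product: 6 nona-1,8-diene-3,7-dione, via bis(bromomagnesium) tetrahedral adduct 5 (not isolated)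
Conditions: CH2=CHMgBr (2.6 equiv), THF, −78 → 0 °C; inverse quench into cold 1 M aq. HCl/Et2O; BHT, used crude
Reagents that add atoms: vinylmagnesium bromide, C=C[Mg]Br
Why: Weinreb ketone synthesis: each amide stops at the magnesium-chelated adduct 5 until the quench, so no tertiary alcohol can form, and the cold acidic inverse quench protonates the released amine before it can add to the vinyl ketones.

Step 3
Reactants: 6 nona-1,8-diene-3,7-dione; 7 triisopropylsilane
Product: 8 (2Z,7Z)-3,7-bis(triisopropylsilyloxy)nona-2,7-diene
Conditions: i-Pr3SiH (2.2 equiv), Pt(0)–1,3-divinyltetramethyldisiloxane complex (0.5 mol% Pt), toluene, 60 °C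
Reagents that add atoms: triisopropylsilane, CC(C)[SiH](C(C)C)C(C)C
Why: Platinum-catalysed 1,4-hydrosilylation of an enone through its s-cis conformer delivers hydrogen to chain C1/C9 and silicon to oxygen, so both enol ethers are fixed on the outer α-carbons (chain C2, C8; Z geometry expected, of no consequence later) without any base or free enolate.

Step 4
Reactants: 8 (2Z,7Z)-3,7-bis(triisopropylsilyloxy)nona-2,7-diene; 9 malonyl dichloride (2 equiv)
Product: 12 bis(2,4,6-trihydroxy-3-methylphenyl)methane, via open-chain bis(acid chloride) 10 (not isolated), via bis(aryl silyl ether) 11 (not isolated)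
Conditions: 9 (2.05 equiv), Et2O (0.05 M), −20 °C → rt, slow addition of 8, no base, Ar; evaporate; TBAF, AcOH, THF, 0 °C
Reagents that add atoms: malonyl dichloride, O=C(Cl)CC(Cl)=O
Why: Proposed new method: each enol ether carbon (chain C2/C8, ring C3) is acylated by one acid chloride group of 9 to give a silyloxocarbenium ion; chloride cannot easily strip the hindered i-Pr3Si group, so the ion loses a proton and, through HCl-mediated equilibration, an O-silyl enol ether towards chain C4/C6 (ring C5) is formed (10), whose carbon attacks the tethered second acid chloride, after which loss of HCl and enolisation should give each benzene ring as its mono-silyl ether (11) and fluoride frees the phenols. The closest known reaction types are the α,α′-annulation of cyclic ketone enol ethers with malonyl dichloride to bicyclo[3.3.1]nonane-2,4,9-triones and the acylation of trimethylsilyl enol ethers with the same reagent, which ends in 4-hydroxy-2-pyranones; the two-directional use on an acyclic bis(enol ether), with aromatisation as the driving force, is not established. Each ring closes by a 6-(enolendo)-exo-trig C-acylation (ring C5–C6 bond) after the intermolecular formation of the ring C2–C3 bond, and no stereocentre is created. The step needs carbon and not oxygen to close each ring, which the silyl group kept on the ketone oxygen secures, since that oxygen can form the lactone only after desilylation. It also needs every malonyl unit to stay within one half, which the outer position of the enol ethers secures: from chain C2 or C8 the only six-membered closure is onto C4 or C6 of the same half, whereas a unit attached first at C4 could bridge to C6.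

Step 5
Reactants: 12 bis(2,4,6-trihydroxy-3-methylphenyl)methane; 13 acetic anhydride
Product: 14 bis(3-acetyl-2,4,6-trihydroxy-5-methylphenyl)methane (CNP0190887.0)
Conditions: Ac2O (2.1 equiv), BF3·OEt2 (solvent), 0 °C → rt, Ar; then ice–water
Reagents that add atoms: acetic anhydride, CC(=O)OC(C)=O
Why: Friedel–Crafts C-acylation of a phloroglucinol can only occur at ring C1, the single unsubstituted carbon of each ring flanked by two hydroxyl groups, and the first acetyl group deactivates its ring against further attack.

Compound list
1 | glutaryl dichloride (pentanedioyl dichloride) | O=C(Cl)CCCC(Cl)=O | starting material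
2 | N,O-dimethylhydroxylamine hydrochloride | CNOC.Cl | starting material
3 | N1,N5-dimethoxy-N1,N5-dimethylpentanediamide | CON(C)C(=O)CCCC(=O)N(C)OC | intermediate
4 | vinylmagnesium bromide | C=C[Mg]Br | starting material
5 | bis(bromomagnesium) 3,7-bis[methoxy(methyl)amino]nona-1,8-diene-3,7-diolate (tetrahedral adduct, diastereomer mixture, not isolated) | C=CC(O[Mg]Br)(CCCC(O[Mg]Br)(C=C)N(C)OC)N(C)OC | intermediate
6 | nona-1,8-diene-3,7-dione | C=CC(=O)CCCC(=O)C=C | intermediate
7 | triisopropylsilane | CC(C)[SiH](C(C)C)C(C)C | starting material
8 | (2Z,7Z)-3,7-bis(triisopropylsilyloxy)nona-2,7-diene | C/C=C(\O[Si](C(C)C)(C(C)C)C(C)C)CCC/C(O[Si](C(C)C)(C(C)C)C(C)C)=C/C | intermediate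
9 | malonyl dichloride | O=C(Cl)CC(Cl)=O | starting material
10 | 4,10-dimethyl-3,11-dioxo-5,9-bis(triisopropylsilyloxy)trideca-5,8-dienedioyl dichloride (not isolated; stereoisomer mixture, descriptors omitted because both stereocentres and both alkene geometries are erased on aromatisation) | O=C(Cl)CC(=O)C(C)C(O[Si](C(C)C)(C(C)C)C(C)C)=CCC=C(O[Si](C(C)C)(C(C)C)C(C)C)C(C)C(=O)CC(Cl)=O | intermediate
11 | bis[4,6-dihydroxy-3-methyl-2-(triisopropylsilyloxy)phenyl]methane (not isolated) | Cc1c(O)cc(O)c(Cc2c(O)cc(O)c(C)c2O[Si](C(C)C)(C(C)C)C(C)C)c1O[Si](C(C)C)(C(C)C)C(C)C | intermediate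
12 | bis(2,4,6-trihydroxy-3-methylphenyl)methane | Cc1c(O)cc(O)c(Cc2c(O)cc(O)c(C)c2O)c1O | intermediate
13 | acetic anhydride | CC(=O)OC(C)=O | starting material
14 | bis(3-acetyl-2,4,6-trihydroxy-5-methylphenyl)methane (CNP0190887.0; achiral) | CC(=O)c1c(O)c(C)c(O)c(Cc2c(O)c(C)c(O)c(C(C)=O)c2O)c1O | target

Step count and risks
Total step count: 5. Longest linear sequence: 5 steps (1 → 3 → 6 → 8 → 12 → 14).

Steps most likely to fail:

1. Step 4 (proposed new method). Three processes may divert it:
   - The silyl group may be lost from the silyloxocarbenium ion before the second C-acylation, after which the freed ketone oxygen closes to the lactone.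
   - Acid may shift a still unreacted enol ether to the inner α-carbon, which allows one malonyl unit to bridge chain C4 and C6.
   - Acid chloride not yet consumed may acylate the electron-rich product rings.

   Fallback with known chemistry, setting out from 8 and coming back at 12: 8 would be C-acylated at both enol ether carbons with methyl malonyl chloride (ZnCl2, CH2Cl2; Lewis-acid-promoted acylation of a silyl enol ether by an acid chloride) to give the bis(3,5-dioxo ester) dimethyl 4,10-dimethyl-3,5,9,11-tetraoxotridecanedioate F1. F1 would then be closed at carbon by a twofold intramolecular Claisen condensation under forcing base (NaOMe, then heating of the dry sodium salt to about 180 °C, then aq. HCl). This is the established, if harsh, way from 3,5-dioxo esters to phloroglucinols and should give 12.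

2. Step 5. Before both rings are deactivated, acid may protonate the ipso carbons of the electron-rich diarylmethane and exchange the bridge (retro-Friedel–Crafts). Partial O-acetylation may also occur. Fallback, setting out from 12 and coming back at 14: a Hoesch reaction (MeCN, HCl gas, ZnCl2, Et2O, 0 °C) uses a nitrilium electrophile that attacks only carbon at low temperature. It should give the bis(ketiminium) salt 1,1'-[methylenebis(2,4,6-trihydroxy-5-methyl-3,1-phenylene)]bis(ethan-1-iminium) dichloride F2, in which each ring is deactivated as soon as it has reacted and which is expected to separate from the ether; hydrolysis in hot water should then give 14.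

3. Step 2. The released N,O-dimethylhydroxylamine may add in conjugate fashion to the vinyl ketones during the quench, and the bis(enone) may polymerise on concentration. Fallback, setting out from 3 and coming back at 8 (it also bypasses step 3): 3 would be treated with ethylmagnesium bromide (THF, 0 °C) to give nonane-3,7-dione F3. Soft enolisation (i-Pr3SiOTf, Et3N, CH2Cl2, 0 °C) would then give 8 together with its double-bond isomers (2Z,6Z)-3,7-bis(triisopropylsilyloxy)nona-2,6-diene F4 and (3Z,6Z)-3,7-bis(triisopropylsilyloxy)nona-3,6-diene F5. The mixture would be taken into step 4; lower efficiency is expected there, because only enol ethers at chain C2/C8 exclude the C4–C6 bridging.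

Further compounds
F1 | step 4 | dimethyl 4,10-dimethyl-3,5,9,11-tetraoxotridecanedioate | COC(=O)CC(=O)C(C)C(=O)CCCC(=O)C(C)C(=O)CC(=O)OC
F2 | step 5 | 1,1'-[methylenebis(2,4,6-trihydroxy-5-methyl-3,1-phenylene)]bis(ethan-1-iminium) dichloride | CC(=[NH2+])c1c(O)c(C)c(O)c(Cc2c(O)c(C)c(O)c(C(C)=[NH2+])c2O)c1O.[Cl-].[Cl-]
F3 | step 2 | nonane-3,7-dione | CCC(=O)CCCC(=O)CC
F4 | step 2 | (2Z,6Z)-3,7-bis(triisopropylsilyloxy)nona-2,6-diene | C/C=C(\O[Si](C(C)C)(C(C)C)C(C)C)CC/C=C(/CC)O[Si](C(C)C)(C(C)C)C(C)C
F5 | step 2 | (3Z,6Z)-3,7-bis(triisopropylsilyloxy)nona-3,6-diene | CC/C(O[Si](C(C)C)(C(C)C)C(C)C)=C/C/C=C(/CC)O[Si](C(C)C)(C(C)C)C(C)C
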